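A pitfall with mirror-image products is to read the excess as a property of the temperature, when the product may be turning into its mirror image while it is being made.

the same everywhere: D 32 mM; X 13 mM (held); J 32 µM; Z 32 mM; time 8.0 h

| flask | temperature | remark |
|---|---|---|
| east | 25 °C |  |
| south | 50 °C |  |
| north-west |  | at 25 °C until 4.0 h, from then on at 50 °C |

1. the best flask by excess of G.D over G.Z; "all alike" if 1.5 percentage points covers them all (east / south / north-west / all alike)
2. excess of G.D over G.Z at the end, east
3. excess of G.D over G.Z at the end, south
4. excess of G.D over G.Z at the end, north-west

- G is single-handed; D and Z are mirror images of each other, charged as a racemate, each of them at the stated concentration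
- at the start none of G is dissolved
- at 50 °C the constants are as listed, elsewhere as the activation energies make them
- an excess is the difference of the two amounts in percent of their sum
- an excess is below zero if the other one leads
- the handed part of G does not stay in what it makes, so the products of the two hands are mirror images too

    G + D → G.D (k1 = 0.15 L mol⁻¹ min⁻¹, Ea1 = 83.0 kJ mol⁻¹)
    G + Z → G.Z (k2 = 0.056 L mol⁻¹ min⁻¹, Ea2 = 53.0 kJ mol⁻¹)
    X ⇌ G, rate k3*(csat - [G]) (k3 = 0.0041 min⁻¹, csat = 13 mM)
    G + J → G.J (k4 = 0.21 L mol⁻¹ min⁻¹, Ea4 = 66.0 kJ mol⁻¹)
    G.D ⇌ G.Z (k5 = 0.0016 min⁻¹, Ea5 = 104 kJ mol⁻¹)
    D + J ⇌ Z + J, rate k6*[J]*[D] forward; the back reaction follows from the equilibrium constant (k6 = 140 L mol⁻¹ min⁻¹, Ea6 = 40.0 kJ mol⁻¹)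
    (constants at 50 °C)

Two colleagues disagree. The first divides one rate by the other. G.D forms in proportion to G times D, and G.Z in proportion to G times Z, so G and time drop out of the quotient. D and Z cancel as well if they stay equal, and at 50 °C they should stay nearly so, because J as charged evens them out with a rate constant of 0.00896 min⁻¹, more than the 0.00195 min⁻¹ at which even saturated G removes D. What remains at 50 °C is 2.68: the selectivity factor s, G.D made per G.Z made at equal D and Z.

The step to G.D has the higher activation energy, by 30.0 kJ mol⁻¹. The step to G.Z speeds up 5.2 times between the two temperatures, and the logarithm of such a factor scales with activation energy, so the selectivity factor falls to 1.05 at 25 °C. Fresh product carries an excess of s minus one over s plus one, which is 45.6% hot, and for east 2.45%.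

The first colleague adds a leak. G.D and G.Z interconvert, so their excess decays with a time constant τ, equal to one over twice the rate constant, which is 5.21 h at 50 °C. If product is made steadily for a time t, the mean surviving share is τ/t times one minus exp(−t/τ). That gives 0.511 for south and 0.698 for the hot stretch of north-west.

The second colleague argues from the end state, which is thermodynamic rather than kinetic control. The two products have the same energy, so their excess heads for zero. South runs for 8.0 h, longer than τ, and what it makes first keeps a share of 0.215 of its excess. In east the relaxation half-life of G.D and G.Z by this step alone, both ways together, is 92.7 h, long against 8.0 h, so the second colleague bets on east.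

My own reckoning takes the first side and ignores what north-west makes while cold. South comes to 23.3% and north-west to 31.9%, so north-west leads.

The forecast, on the same side, names north-west with 2.2% for east, 24.5% for south and 27.3% for north-west, lower than my north-west, holding that “the flask heated only for the last 4 h keeps slightly more than the one hot for all 8 h”.

The simulation gives north-west as the best flask, with 2.36% for east, 24.2% for south and 27.5% for north-west.

The second colleague's view holds for a far longer run: after 80.0 h east stands at 1.67%, above south at −0.637% and north-west at −0.657%. Back at 8.0 h, dividing south's result by the excess that s gives leaves a share of 0.530.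

A further flask is like east but holds 0.054 mM of J. J does not enter the selectivity factor, so at 25 °C it again gives about 2.44%. The simulation gives 2.37%.

Its constants are those of an exercise; the result is computed.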